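The target is a centrosymmetric α-truxillate cyclobutane whose two carboxyl carbons acylate N1 of two identical 5,6-dihydropyridin-2(1H)-one rings. Each lactam is disconnected at C2–C3 and C2–N1, so that its C2 carbonyl becomes carbon monoxide. In the last step a twofold palladium-catalysed carbonylative cyclisation of an open-chain bis[(Z)-4-iodobut-3-enyl] diamide joins CO to the vinyl carbon C3 (the C3–C2 bond) and closes both six-membered rings onto the amide nitrogens, creating both imides in one operation. It exploits the cis C3=C4 alkene attached to C2 in each ring and the inversion symmetry relating the two rings. The diamide comes from the solid-state head-to-tail [2+2] photodimer of 3,4-dimethoxycinnamic acid and but-3-yn-1-amine.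

Key step: step 5

Remark: the target is the achiral, centrosymmetric (meso) diastereomer, so only relative configuration has to be controlled. Every step acts on two equivalent sites: step 1 joins two molecules of 1, step 2 consumes two molecules of 3, and steps 3 to 5 each consume two equivalents of their reagent. Where a second molecule of a numbered compound is consumed, it is entered as the reaction partner under "Reagents that add atoms". The two arms react independently, so each twofold transformation is written as one step and the transient half-converted species is not numbered.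

Step 1
Reactants: 1 (E)-3,4-dimethoxycinnamic acid (two molecules combine: an inversion-related pair in the crystal)
Product: 2 (1α,2α,3β,4β)-2,4-bis(3,4-dimethoxyphenyl)cyclobutane-1,3-dicarboxylic acid (α-truxillic type; aryl groups mutually trans, carboxyl groups mutually trans)
Conditions: hν (medium-pressure mercury lamp, Pyrex filter), finely ground crystals of 1 (head-to-tail stacked polymorph) suspended in water, rt
Reagents that add atoms: (E)-3,4-dimethoxycinnamic acid (second molecule of 1), COc1ccc(/C=C/C(=O)O)cc1OC
Why: Topochemical [2+2] photocycloaddition between two molecules of 1: antiparallel, inversion-related pairs of alkenes lying within about 4.2 Å should give only the head-to-tail dimer, and since each E-alkene keeps its trans geometry and the pair is centrosymmetric, all four stereocentres are set at once as the meso α-truxillic arrangement.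

Step 2
Reactants: 2 (1α,2α,3β,4β)-2,4-bis(3,4-dimethoxyphenyl)cyclobutane-1,3-dicarboxylic acid; 3 but-3-yn-1-amine (two molecules are taken up, one per carboxyl group)
Product: 5 (1α,2α,3β,4β)-N1,N3-di(but-3-yn-1-yl)-2,4-bis(3,4-dimethoxyphenyl)cyclobutane-1,3-dicarboxamide, via diacid dichloride 4 (not isolated)
Conditions: (COCl)2, DMF (cat.), CH2Cl2, 0 °C to rt, evaporate; then 3 (2.5 equiv), pyridine, CH2Cl2, 0 °C to rt
Reagents that add atoms: but-3-yn-1-amine (second molecule of 3), C#CCCN
Why: Twofold acid chloride formation followed by twofold amide formation (nucleophilic acyl substitution), each acyl chloride taking up one molecule of 3; the 1,3-trans diacid cannot close to a cyclic anhydride, and fast aminolysis with the weak base pyridine should prevent ketene formation, so the α-stereocentres are retained.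

Step 3
Reactants: 5 (1α,2α,3β,4β)-N1,N3-di(but-3-yn-1-yl)-2,4-bis(3,4-dimethoxyphenyl)cyclobutane-1,3-dicarboxamide
Product: 6 (1α,2α,3β,4β)-N1,N3-bis(4-iodobut-3-yn-1-yl)-2,4-bis(3,4-dimethoxyphenyl)cyclobutane-1,3-dicarboxamide
Conditions: N-iodosuccinimide (2.4 equiv), AgNO3 (20 mol %), DMF, rt, dark
Reagents that add atoms: N-iodosuccinimide (two equivalents are consumed), O=C1CCC(=O)N1I
Why: Silver-catalysed iodination of both terminal alkynes through the silver acetylides; under these neutral conditions the dimethoxyarenes and the amide N–H should not be iodinated.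

Step 4
Reactants: 6 (1α,2α,3β,4β)-N1,N3-bis(4-iodobut-3-yn-1-yl)-2,4-bis(3,4-dimethoxyphenyl)cyclobutane-1,3-dicarboxamide
Product: 7 (1α,2α,3β,4β)-N1,N3-bis[(Z)-4-iodobut-3-en-1-yl]-2,4-bis(3,4-dimethoxyphenyl)cyclobutane-1,3-dicarboxamide
Conditions: 2-nitrobenzenesulfonyl hydrazide (excess, in portions), Et3N, THF/i-PrOH, rt, stopped at full consumption of 6
Reagents that add atoms: none
Why: Diimide semi-reduction of a 1-iodoalkyne: diimide generated in the flask delivers both hydrogens to the same face of each triple bond, which fixes the Z geometry of each iodoalkene, and the molecule holds no other C=C or C≡C bond that could be reduced.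

Step 5
Reactants: 7 (1α,2α,3β,4β)-N1,N3-bis[(Z)-4-iodobut-3-en-1-yl]-2,4-bis(3,4-dimethoxyphenyl)cyclobutane-1,3-dicarboxamide
Product: 8 1,1'-[(1α,2α,3β,4β)-2,4-bis(3,4-dimethoxyphenyl)cyclobutane-1,3-dicarbonyl]bis(5,6-dihydropyridin-2(1H)-one) (CNP0199212.1)
Conditions: Pd(OAc)2 (10 mol %), Xantphos (12 mol %), CO (1 atm), Et3N (4 equiv), toluene, 70 °C
Reagents that add atoms: carbon monoxide (two equivalents are consumed), [C-]#[O+]
Why: Zerovalent palladium (formed in the flask from Pd(OAc)2 and Xantphos) adds oxidatively to each (Z)-C–I bond with retention, CO inserts to give a (Z)-acryloyl complex of divalent palladium (this creates the C3–C2 bond), and the tethered amide nitrogen, deprotonated by Et3N, attacks the acyl carbon or eliminates reductively from a seven-membered acyl(amidato)palladacycle, which closes the lactam and returns zerovalent palladium. The closest known reaction type is the palladium-catalysed intramolecular aminocarbonylation of vinyl halides to α,β-unsaturated lactams, together with the carbonylative cyclisation of halo-amides to cyclic imides. Each of the two rings closes in the 6-exo-trig mode at the acyl carbon, its six atoms being N1, the new CO carbon C2, C3, C4, C5 and C6. No stereocentre is formed: the Z geometry fixed in step 4 becomes the endocyclic cis C3=C4 bond, and the four cyclobutane centres set in step 1 are not touched. The step needs CO insertion to outrun direct C–N coupling of the vinylpalladium (secured by the CO atmosphere and the weak amine base), N- over O-acylation (six-membered imide against an eight-membered isoimide) and ring closure over intermolecular acylation (short tether, moderate dilution). The mild base and temperature should also spare the epimerisable C–H next to each new imide.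

Compound list
1 | (E)-3,4-dimethoxycinnamic acid | COc1ccc(/C=C/C(=O)O)cc1OC | starting material
2 | (1α,2α,3β,4β)-2,4-bis(3,4-dimethoxyphenyl)cyclobutane-1,3-dicarboxylic acid | COc1ccc([C@H]2[C@H](C(=O)O)[C@H](c3ccc(OC)c(OC)c3)[C@H]2C(=O)O)cc1OC | intermediate
3 | but-3-yn-1-amine | C#CCCN | starting material
4 | (1α,2α,3β,4β)-2,4-bis(3,4-dimethoxyphenyl)cyclobutane-1,3-dicarbonyl dichloride | COc1ccc([C@H]2[C@H](C(=O)Cl)[C@H](c3ccc(OC)c(OC)c3)[C@H]2C(=O)Cl)cc1OC | intermediate (not isolated)
5 | (1α,2α,3β,4β)-N1,N3-di(but-3-yn-1-yl)-2,4-bis(3,4-dimethoxyphenyl)cyclobutane-1,3-dicarboxamide | COc1ccc([C@H]2[C@H](C(=O)NCCC#C)[C@H](c3ccc(OC)c(OC)c3)[C@H]2C(=O)NCCC#C)cc1OC | intermediate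
6 | (1α,2α,3β,4β)-N1,N3-bis(4-iodobut-3-yn-1-yl)-2,4-bis(3,4-dimethoxyphenyl)cyclobutane-1,3-dicarboxamide | COc1ccc([C@H]2[C@H](C(=O)NCCC#CI)[C@H](c3ccc(OC)c(OC)c3)[C@H]2C(=O)NCCC#CI)cc1OC | intermediate
7 | (1α,2α,3β,4β)-N1,N3-bis[(Z)-4-iodobut-3-en-1-yl]-2,4-bis(3,4-dimethoxyphenyl)cyclobutane-1,3-dicarboxamide | COc1ccc([C@H]2[C@H](C(=O)NCC/C=C\I)[C@H](c3ccc(OC)c(OC)c3)[C@H]2C(=O)NCC/C=C\I)cc1OC | intermediate
8 | 1,1'-[(1α,2α,3β,4β)-2,4-bis(3,4-dimethoxyphenyl)cyclobutane-1,3-dicarbonyl]bis(5,6-dihydropyridin-2(1H)-one) | COc1ccc([C@H]2[C@H](C(=O)N3CCC=CC3=O)[C@H](c3ccc(OC)c(OC)c3)[C@H]2C(=O)N2CCC=CC2=O)cc1OC | target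

Total step count: 5. Longest linear sequence: 5 steps (1 → 2 → 5 → 6 → 7 → 8).

Steps most likely to fail

Step 5 (key step). The secondary amide is a weak nucleophile, so capture of the acylpalladium may be slow and let it drift into hydrolysis or intermolecular acylation. Direct C–N coupling of the vinylpalladium may compete with CO insertion, and prolonged heating with base may epimerise the C–H next to the new imides. The fallback keeps the same carbonylative closure of the C3–C2 bond but performs it on a free amine before attachment to the core. It sets out from 3, uses 4 from step 2 and comes back at 8. Amine 3 is protected with Boc2O to give tert-butyl but-3-yn-1-ylcarbamate F1, which is iodinated (N-iodosuccinimide, AgNO3 cat.) to tert-butyl (4-iodobut-3-yn-1-yl)carbamate F2. Diimide reduction gives tert-butyl [(Z)-4-iodobut-3-en-1-yl]carbamate F3, and HCl in dioxane removes the carbamate to give (Z)-4-iodobut-3-en-1-amine hydrochloride F4. Cyclocarbonylation of F4 (Pd(PPh3)4, CO 1 atm, Et3N, MeCN, 60 °C) should close the ring with the far more nucleophilic primary amine and give 5,6-dihydropyridin-2(1H)-one F5. Deprotonation of F5 (n-BuLi, THF, −78 °C) and acylation of two molecules of the lithium salt by the two acyl chlorides of 4 should then deliver 8.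

Step 1. The acid may crystallise in a photostable or wrongly stacked packing, or the lattice may break down during irradiation so that conversion stalls or other dimers form. As no numbered compound precedes step 1, the fallback replaces 1 by a commercial acid whose crystals are expected to pack head-to-tail, and comes back at 2. Two molecules of (E)-4-acetoxy-3-methoxycinnamic acid F6 are joined by irradiation in the solid state to give the 4,4'-diacetoxy α-truxillic diacid F7. Aqueous NaOH cleaves the acetates to the bis-phenol diacid F8. Methylation of both phenols with Me2SO4 in aqueous NaOH, followed by brief heating with NaOH to cleave any methyl ester and acidification, should give 2.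

Step 4. Diimide may over-reduce the vinyl iodide to the alkyl iodide or leave one arm unreduced, which on a twofold substrate gives mixtures that are hard to separate. The fallback builds the Z-iodoalkene by olefination instead of reduction; it sets out from 4 and comes back at 7. Acylation of two molecules of 3,3-diethoxypropan-1-amine with 4 (pyridine, CH2Cl2) gives the bis(3,3-diethoxypropyl) diamide F9. Mild acid hydrolysis (aqueous HCl, THF) releases the bis(3-oxopropyl) diamide F10. Twofold Stork–Zhao olefination (Ph3P(CH2I)I, NaN(SiMe3)2 in excess to allow for the amide N–H, THF/DMPU, −78 °C) should give the Z,Z-diiodide 7.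

Further compounds
F1 | step 5 | tert-butyl but-3-yn-1-ylcarbamate | C#CCCNC(=O)OC(C)(C)C
F2 | step 5 | tert-butyl (4-iodobut-3-yn-1-yl)carbamate | IC#CCCNC(=O)OC(C)(C)C
F3 | step 5 | tert-butyl [(Z)-4-iodobut-3-en-1-yl]carbamate | I/C=C\CCNC(=O)OC(C)(C)C
F4 | step 5 | (Z)-4-iodobut-3-en-1-amine hydrochloride | NCC/C=C\I.Cl
F5 | step 5 | 5,6-dihydropyridin-2(1H)-one | O=C1C=CCCN1
F6 | step 1 | (E)-4-acetoxy-3-methoxycinnamic acid | CC(=O)Oc1ccc(/C=C/C(=O)O)cc1OC
F7 | step 1 | (1α,2α,3β,4β)-2,4-bis(4-acetoxy-3-methoxyphenyl)cyclobutane-1,3-dicarboxylic acid | CC(=O)Oc1ccc([C@H]2[C@H](C(=O)O)[C@H](c3ccc(OC(C)=O)c(OC)c3)[C@H]2C(=O)O)cc1OC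
F8 | step 1 | (1α,2α,3β,4β)-2,4-bis(4-hydroxy-3-methoxyphenyl)cyclobutane-1,3-dicarboxylic acid | Oc1ccc([C@H]2[C@H](C(=O)O)[C@H](c3ccc(O)c(OC)c3)[C@H]2C(=O)O)cc1OC
F9 | step 4 | (1α,2α,3β,4β)-N1,N3-bis(3,3-diethoxypropyl)-2,4-bis(3,4-dimethoxyphenyl)cyclobutane-1,3-dicarboxamide | COc1ccc([C@H]2[C@H](C(=O)NCCC(OCC)OCC)[C@H](c3ccc(OC)c(OC)c3)[C@H]2C(=O)NCCC(OCC)OCC)cc1OC
F10 | step 4 | (1α,2α,3β,4β)-N1,N3-bis(3-oxopropyl)-2,4-bis(3,4-dimethoxyphenyl)cyclobutane-1,3-dicarboxamide | COc1ccc([C@H]2[C@H](C(=O)NCCC=O)[C@H](c3ccc(OC)c(OC)c3)[C@H]2C(=O)NCCC=O)cc1OC
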